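Two questions carry my reckoning for the flasks winter and spring, in each of which a single-handed reagent is fed in portions to a pair of mirror-image substrates.

| flask | left-handed substrate | right-handed substrate | reagent | temperature | remark | time |
|---|---|---|---|---|---|---|
| theta | 0.21 M | 0.21 M | 0.32 M (in portions, 3) | −25 °C | run made earlier; portions every 4.0 h |  |
| epsilon | 0.21 M | 0.21 M | 0.41 M (in portions, 3) | 0 °C | run made earlier; portions every 4.0 h |  |
| gamma | 0.21 M | 0.21 M | 0.48 M (in portions, 3) | −25 °C | run made earlier; portions every 4.0 h |  |
| winter | 0.21 M | 0.21 M | 0.300 M (in portions, 3) |  | at 20 °C throughout; the portions of reagent follow each other after 4.0 h, the first at the start | 1.2 d |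
| spring | 0.21 M | 0.21 M | 0.630 M (in portions, 3) |  | at −20 °C until 40 h, from then on at 20 °C; the portions of reagent follow each other after 4.0 h, the first at the start | 5.0 d |

- theta (time / d: left-handed product / %): 0.208: 3; 0.500: 16; 1.04: 24; 2.50: 25
- epsilon (time / h: left-handed product / %): 3.00: 14; 8.00: 28; 15.0: 39; 20.0: 37
- gamma (time / d: left-handed product / %): 0.208: 9; 0.500: 21; 1.04: 27; 2.50: 30

(scatter of a reading: 1.5 percentage points)

* which one finishes higher in amount of left-handed product, in percent of the left-handed substrate and right-handed substrate together charged ("neither" within 2 percentage points) (winter / spring / neither)
* amount of left-handed product at the end, in percent of the left-handed substrate and right-handed substrate together charged, winter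
* amount of left-handed product at the end, in percent of the left-handed substrate and right-handed substrate together charged, spring

- reagent is single-handed; left-handed substrate and right-handed substrate are mirror images of each other, charged as a racemate, each of them at the stated concentration
- the analysis behind the earlier runs scatters by 1.5 percentage points, standard deviation
- steps thought possible: right-handed substrate <-> achiral form; 2 reagent -> homo dimer; left-handed substrate <-> achiral form; reagent + right-handed substrate -> right-handed product; reagent + left-handed substrate -> left-handed product
- the handed part of reagent does not stay in what it makes, so the products of the two hands are mirror images too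

The first question is what a charge of reagent buys, since a reagent molecule stands at a fork: left-handed substrate, right-handed substrate, or a second reagent molecule. I call the catch the left-handed product at the plateau, in M, over the reagent charged, in M. From the last reading of each, the catch reads 0.328 in theta and 0.263 in gamma, both at −25 °C. So in these two readings the catch falls as the charge rises, and I read a charge penalty, the fall of the catch per molar of reagent at one temperature, of 0.410 M⁻¹.

The second question is what catch each new charge gets. Epsilon's last two readings give a catch of 0.389 at 0 °C. Moved to winter's charge by the penalty, which I assume carries over although I read it at −25 °C, this becomes 0.434, hence 31.0 %, with the further warming not counted. Theta reads 24 % at 1.04 d and 25 % at 2.50 d, gamma 27 % and 30 % at the same times, so I take these cold runs as close to their plateaus at a time sooner than spring's change of temperature, and I treat spring as a cold flask. Gamma's catch moved to spring's charge becomes 0.201, hence 30.1 %, with the step from −25 °C to spring's −20 °C not counted. That is a gap of 0.90 percentage points, below the margin, so I call it a tie.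

The forecast also says neither, with higher numbers than mine, 34 % (26 % to 43 %) for winter and 36 % (31 % to 44 %) for spring, holding that “Warming then adds little because hardly any reagent remains”.

The flasks give 31.7 % for winter and 37.1 % for spring, so spring finishes higher.

    right-handed substrate ⇌ achiral form (K = 0.349, k = 6.01 × 10⁻⁴ min⁻¹, Ea = 84.0 kJ mol⁻¹, ΔH = 1.00 kJ mol⁻¹)
    2 reagent → homo dimer (k = 0.00688 M⁻¹ min⁻¹, Ea = 60.0 kJ mol⁻¹)
    left-handed substrate ⇌ achiral form (K = 0.349, k = 6.01 × 10⁻⁴ min⁻¹, Ea = 84.0 kJ mol⁻¹, ΔH = 1.00 kJ mol⁻¹)
    reagent + right-handed substrate → right-handed product (k = 0.00383 M⁻¹ min⁻¹, Ea = 72.0 kJ mol⁻¹)
    reagent + left-handed substrate → left-handed product (k = 0.00732 M⁻¹ min⁻¹, Ea = 66.0 kJ mol⁻¹)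
    (constants at −20 °C)

Winter's catch is 0.444 against my 0.434, while spring's is 0.247, above my 0.201, and there we part. In spring at its first temperature, with the other concentrations as charged, reagent's half-life by the step to left-handed product alone is 0.31 d against 0.60 d by the step to right-handed product, a selectivity factor of 1.91, whereas in winter at 0.170 d the half-life of left-handed substrate by its step to product is 0.47 h and that of right-handed substrate by its step is 0.61 h, a factor of 1.30. On the neighbour of winter charged with 0.12 M, at winter's temperature, the penalty read at −25 °C lifts winter's catch to 0.517, which means 14.8 %, and that flask gives 14.8 %.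

The readings were generated by integration from invented constants.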